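**Retrosynthetic overview**

1. The last C–C bond made is the one between the sp2 CH terminus of the (Z,E)-diene and the side-chain carbinol carbon. Cutting it gives (1Z,3E)-dienyl iodide 12 and epoxy aldehyde 22, two electrophilic carbons that are joined by reductive polarity reversal (Ni/Cr), which also sets the carbinol stereocentre; desilylation then gives the target.
2. Enabling feature: the carbinol carbon lies between a β,β-disubstituted alkenyl CH and C-1 of the 7-oxabicyclo[4.1.0]heptene, a fully substituted oxirane carbon. The aldehyde placed there has no α-hydrogen, and the alkenyl metal keeps its geometry. Without the oxirane oxygen and the side chain, ring B (a cis-2,5-bis(hydroxymethyl)cyclohexa-2,5-diene-1,4-diol) is C2-symmetric.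
3. Fragment 22: ring B is bought as dimethyl succinylsuccinate 13 and worked in two directions (asymmetric hydrogenation, double selenoxide elimination, ester reduction). Monosilylation breaks the symmetry, and a hydroxyl-directed epoxidation closes the oxirane (ring C) before oxidation to the aldehyde.
4. Fragment 12: ring A is closed by a trivalent-titanium radical cyclisation of (R)-6,7-epoxygeranyl acetate. The iodo-diene is attached by Julia–Kocienski olefination with (Z)-3-iodo-2-methylacrolein 11, made from propargyl alcohol.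
5. Order of ring formation: ring A (step 2), then oxirane ring C on the preformed ring B (step 16); the key step closes no ring.

Key step: step 18

Assumption 1: the (S)-oxazoline–sulfonamide ligand in step 18 is taken to deliver the dienyl group to the Si face of the formyl group; if its sense is the opposite, the antipode from (R)-valinol is used with no other change.
Assumption 2: (S)-BINAP–Ru is taken to give (S)-carbinols from 13, as it does from simple β-keto esters; the ester-bearing centres of 14 and 15 are drawn as dynamic kinetic resolution should set them and are erased in steps 12 and 13.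

**Route**

Step 1
Reactants: 1 geranyl acetate
Product: 2 (2E)-5-[(2R)-3,3-dimethyloxiran-2-yl]-3-methylpent-2-en-1-yl acetate
Conditions: D-fructose-derived Shi ketone (1,2:4,5-di-O-isopropylidene-β-D-erythro-2,3-hexodiulo-2,6-pyranose, 0.3 equiv), Oxone (2KHSO5·KHSO4·K2SO4), K2CO3, Bu4NHSO4, Na2B4O7 buffer, MeCN–CH2(OMe)2–H2O, 0 °C
Reagents that add atoms: potassium peroxymonosulfate (the oxidant in Oxone), [K+].[O-]S(=O)(=O)OO
Why: Shi asymmetric epoxidation, in which the chiral dioxirane attacks the electron-rich 6,7-alkene (the 2,3-alkene is deactivated by the allylic acetate) through a spiro transition state and should give the (R)-epoxide that later becomes the carbinol centre of ring A.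

Step 2
Reactants: 2 (2E)-5-[(2R)-3,3-dimethyloxiran-2-yl]-3-methylpent-2-en-1-yl acetate
Product: 3 [(1S,3R)-3-hydroxy-2,2-dimethyl-6-methylidenecyclohexyl]methyl acetate
Conditions: Cp2TiCl2 (2.5 equiv), Mn dust, THF, 25 °C (Cp2TiCl formed in the flask); then 1 M HCl
Reagents that add atoms: none
Why: Radical epoxy-polyene cyclisation mediated by Cp2TiCl (trivalent titanium): homolytic opening of the oxirane gives the tertiary radical, which closes ring A by 6-endo-trig attack on the trisubstituted alkene through a chair with the titanoxy and acetoxymethyl groups both equatorial (cis-1,3; the carbinol centre comes from the epoxide and the ring CH centre from the chair), after which the new tertiary radical is trapped by a second Cp2TiCl and loses a methyl β-hydrogen to give the exocyclic alkene.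

Step 3
Reactants: 3 [(1S,3R)-3-hydroxy-2,2-dimethyl-6-methylidenecyclohexyl]methyl acetate
Product: 4 (1R,3S)-3-(hydroxymethyl)-2,2-dimethyl-4-methylidenecyclohexan-1-ol
Conditions: K2CO3 (cat.), MeOH, 25 °C
Reagents that add atoms: none
Why: Base-catalysed transesterification of the primary acetate, which touches no stereocentre.

Step 4
Reactants: 4 (1R,3S)-3-(hydroxymethyl)-2,2-dimethyl-4-methylidenecyclohexan-1-ol
Product: 5 (1R,3S)-2,2-dimethyl-4-methylidene-3-{[(1-phenyl-1H-tetrazol-5-yl)sulfanyl]methyl}cyclohexan-1-ol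
Conditions: 1-phenyl-1H-tetrazole-5-thiol, PPh3, iPrO2CN=NCO2iPr, THF, 0 → 25 °C
Reagents that add atoms: 1-phenyl-1H-tetrazole-5-thiol, SC1=NN=NN1c1ccccc1
Why: Mitsunobu thioetherification, in which only the primary hydroxyl should react because the secondary hydroxyl next to the gem-dimethyl carbon is too hindered.

Step 5
Reactants: 5 (1R,3S)-2,2-dimethyl-4-methylidene-3-{[(1-phenyl-1H-tetrazol-5-yl)sulfanyl]methyl}cyclohexan-1-ol
Product: 6 (1R,3S)-2,2-dimethyl-4-methylidene-3-{[(1-phenyl-1H-tetrazol-5-yl)sulfonyl]methyl}cyclohexan-1-ol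
Conditions: (NH4)6Mo7O24·4H2O (10 mol%), 30% H2O2, EtOH, 0 → 25 °C
Reagents that add atoms: hydrogen peroxide, OO
Why: Molybdate-catalysed oxidation of sulfide to sulfone, the usual prelude to a Julia–Kocienski olefination, which should leave the unactivated 1,1-disubstituted alkene alone.

Step 6
Reactants: 6 (1R,3S)-2,2-dimethyl-4-methylidene-3-{[(1-phenyl-1H-tetrazol-5-yl)sulfonyl]methyl}cyclohexan-1-ol
Product: 7 5-({[(1S,3R)-2,2-dimethyl-6-methylidene-3-(triethylsilyloxy)cyclohexyl]methyl}sulfonyl)-1-phenyl-1H-tetrazole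
Conditions: Et3SiOTf, 2,6-lutidine, CH2Cl2, −78 → 0 °C
Reagents that add atoms: triethylsilyl trifluoromethanesulfonate, CC[Si](CC)(CC)OS(=O)(=O)C(F)(F)F
Why: Silylation of the hindered secondary alcohol with the silyl triflate, placed after step 5 so that the acid-labile triethylsilyl ether never meets the acidic peroxide medium.

Step 7
Reactants: 8 prop-2-yn-1-ol
Product: 10 (2Z)-3-iodo-2-methylprop-2-en-1-ol, via alkenylmagnesium alkoxide 9 (not isolated)
Conditions: MeMgBr (3 equiv), CuI (10 mol%), THF, −10 → 25 °C; then I2, −78 → 0 °C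
Reagents that add atoms: methylmagnesium bromide, C[Mg]Br; iodine, II
Why: Copper-catalysed anti-carbomagnesiation of the propargylic alkoxide (methyl to the internal carbon, magnesium to the terminal carbon cis to the CH2O group in a five-membered chelate) followed by iodinolysis with retention, which fixes the (Z)-trisubstituted alkene of the side chain.

Step 8
Reactants: 10 (2Z)-3-iodo-2-methylprop-2-en-1-ol
Product: 11 (2Z)-3-iodo-2-methylprop-2-enal
Conditions: MnO2 (15 equiv), CH2Cl2, 25 °C, dark; filtered and used at once as a solution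
Reagents that add atoms: none
Why: MnO2 oxidation of an allylic alcohol under neutral conditions, which should keep the (Z)-geometry if the enal is used directly.

Step 9
Reactants: 7 5-({[(1S,3R)-2,2-dimethyl-6-methylidene-3-(triethylsilyloxy)cyclohexyl]methyl}sulfonyl)-1-phenyl-1H-tetrazole; 11 (2Z)-3-iodo-2-methylprop-2-enal
Product: 12 triethyl{[(1R,3S)-3-[(1E,3Z)-4-iodo-3-methylbuta-1,3-dien-1-yl]-2,2-dimethyl-4-methylidenecyclohexyl]oxy}silane
Conditions: KN(SiMe3)2, MeOCH2CH2OMe, −60 °C; then 11, −60 → 0 °C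
Reagents that add atoms: none
Why: Julia–Kocienski olefination, in which the metalated tetrazolyl sulfone adds to the enal and Smiles rearrangement with loss of SO2 and tetrazolone gives the alkene; the β-branched sulfone should favour the (E)-isomer and the iodoalkene should keep its geometry at low temperature.

Step 10
Reactants: 13 dimethyl 2,5-dioxocyclohexane-1,4-dicarboxylate (dimethyl succinylsuccinate)
Product: 14 dimethyl (1S,2S,4S,5S)-2,5-dihydroxycyclohexane-1,4-dicarboxylate
Conditions: Ru2Cl4[(S)-BINAP]2·NEt3 (1 mol%), H2 (80 atm), MeOH–CH2Cl2, 60 °C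
Reagents that add atoms: none
Why: Noyori asymmetric hydrogenation of a cyclic β-keto ester with dynamic kinetic resolution, run in both directions: each carbonyl is reduced from the same face under catalyst control, so both carbinols should be (S), which is the cis-diol, and a mis-set centre gives the separable trans-diol.

Step 11
Reactants: 14 dimethyl (1S,2S,4S,5S)-2,5-dihydroxycyclohexane-1,4-dicarboxylate
Product: 15 dimethyl (1S,2S,4S,5S)-2,5-bis(triethylsilyloxy)cyclohexane-1,4-dicarboxylate
Conditions: Et3SiCl, imidazole, DMF, 0 → 25 °C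
Reagents that add atoms: chlorotriethylsilane, CC[Si](Cl)(CC)CC
Why: Standard silyl ether formation with silyl chloride and imidazole.

Step 12
Reactants: 15 dimethyl (1S,2S,4S,5S)-2,5-bis(triethylsilyloxy)cyclohexane-1,4-dicarboxylate
Product: 16 dimethyl (2S,5S)-1,4-bis(phenylselanyl)-2,5-bis(triethylsilyloxy)cyclohexane-1,4-dicarboxylate (mixture at C-1 and C-4)
Conditions: LiN(iPr)2 (2.5 equiv), THF, −78 °C; then PhSeBr, −78 °C
Reagents that add atoms: benzeneselenenyl bromide, Br[Se]c1ccccc1
Why: Double α-selenenylation of the bis(ester enolate) at −78 °C, where β-elimination of the silyloxy groups should be slow; the new centres are lost in the next step.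

Step 13
Reactants: 16 dimethyl (2S,5S)-1,4-bis(phenylselanyl)-2,5-bis(triethylsilyloxy)cyclohexane-1,4-dicarboxylate
Product: 18 dimethyl (3S,6S)-3,6-bis(triethylsilyloxy)cyclohexa-1,4-diene-1,4-dicarboxylate, via bis-selenoxide 17 (not isolated)
Conditions: 30% H2O2, pyridine, CH2Cl2, 0 → 25 °C
Reagents that add atoms: none
Why: Selenide oxidation and selenoxide syn-elimination, which runs toward the CH2 group and away from the oxygen-bearing carbon and so should give both enoate alkenes without touching the carbinol centres or the C2 axis.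

Step 14
Reactants: 18 dimethyl (3S,6S)-3,6-bis(triethylsilyloxy)cyclohexa-1,4-diene-1,4-dicarboxylate
Product: 19 [(3S,6S)-3,6-bis(triethylsilyloxy)cyclohexa-1,4-diene-1,4-diyl]dimethanol
Conditions: iBu2AlH (5 equiv), CH2Cl2, −78 → −20 °C; aq. KNa tartrate
Reagents that add atoms: none
Why: 1,2-Reduction of both conjugated esters to allylic alcohols with iBu2AlH.

Step 15
Reactants: 19 [(3S,6S)-3,6-bis(triethylsilyloxy)cyclohexa-1,4-diene-1,4-diyl]dimethanol
Product: 20 [(3S,6S)-4-{[tert-butyl(dimethyl)silyl]oxymethyl}-3,6-bis(triethylsilyloxy)cyclohexa-1,4-dien-1-yl]methanol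
Conditions: tBuMe2SiCl (1.0 equiv), imidazole, CH2Cl2, −20 → 0 °C; unreacted 19 recycled
Reagents that add atoms: tert-butyl(chloro)dimethylsilane, CC(C)(C)[Si](C)(C)Cl
Why: Statistical monosilylation of two homotopic primary hydroxyls: because of the C2 axis either hydroxyl gives the same product, so the step only breaks the symmetry.

Step 16
Reactants: 20 [(3S,6S)-4-{[tert-butyl(dimethyl)silyl]oxymethyl}-3,6-bis(triethylsilyloxy)cyclohexa-1,4-dien-1-yl]methanol
Product: 21 [(1S,2S,5R,6S)-4-{[tert-butyl(dimethyl)silyl]oxymethyl}-2,5-bis(triethylsilyloxy)-7-oxabicyclo[4.1.0]hept-3-en-1-yl]methanol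
Conditions: VO(acac)2 (5 mol%), tBuOOH (in decane), CH2Cl2, 0 °C
Reagents that add atoms: tert-butyl hydroperoxide, CC(C)(C)OO
Why: Hydroxyl-directed epoxidation with VO(acac)2 and tBuOOH, in which only the alkene bearing the free CH2OH reacts and oxygen should be delivered to the ring face opposite the two allylic silyloxy groups, setting both oxirane centres.

Step 17
Reactants: 21 [(1S,2S,5R,6S)-4-{[tert-butyl(dimethyl)silyl]oxymethyl}-2,5-bis(triethylsilyloxy)-7-oxabicyclo[4.1.0]hept-3-en-1-yl]methanol
Product: 22 (1S,2S,5R,6S)-4-{[tert-butyl(dimethyl)silyl]oxymethyl}-2,5-bis(triethylsilyloxy)-7-oxabicyclo[4.1.0]hept-3-ene-1-carbaldehyde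
Conditions: Dess–Martin periodinane, NaHCO3, CH2Cl2, 0 → 25 °C
Reagents that add atoms: none
Why: Dess–Martin oxidation of the epoxy alcohol under buffered conditions, giving an aldehyde that has no α-hydrogen and cannot epimerise.

Step 18
Reactants: 12 triethyl{[(1R,3S)-3-[(1E,3Z)-4-iodo-3-methylbuta-1,3-dien-1-yl]-2,2-dimethyl-4-methylidenecyclohexyl]oxy}silane; 22 (1S,2S,5R,6S)-4-{[tert-butyl(dimethyl)silyl]oxymethyl}-2,5-bis(triethylsilyloxy)-7-oxabicyclo[4.1.0]hept-3-ene-1-carbaldehyde
Product: 24 (1S,2Z,4E)-1-[(1S,2S,5R,6S)-4-{[tert-butyl(dimethyl)silyl]oxymethyl}-2,5-bis(triethylsilyloxy)-7-oxabicyclo[4.1.0]hept-3-en-1-yl]-5-[(1S,3R)-2,2-dimethyl-6-methylidene-3-(triethylsilyloxy)cyclohexyl]-3-methylpenta-2,4-dien-1-ol, via dienylchromium species 23 (not isolated)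
Conditions: CrCl2 (4 equiv), (S)-N-[2-(4-isopropyl-4,5-dihydro-1,3-oxazol-2-yl)-6-methylphenyl]methanesulfonamide (4.4 equiv), Et3N (4.4 equiv), THF, 25 °C, 1 h; then NiCl2 (10 mol%), 12 (1.3 equiv), 22 (1 equiv), 25 °C; aq. sodium serinate work-up (ligand recovered)
Reagents that add atoms: none
Why: NiCl2 is reduced by CrCl2 to zerovalent nickel, which inserts into the C–I bond of 12 with retention; the dienyl group passes to chromium to give the trivalent dienylchromium species 23, which adds to the formyl group of 22. The closest known reaction type is the asymmetric Nozaki–Hiyama–Kishi coupling of alkenyl iodides with α-oxygenated aldehydes under a chiral oxazoline–sulfonamide ligand, a reductive union of two carbons that are both electrophilic. The step closes no ring. Its single new stereocentre, the carbinol carbon, is controlled by addition anti to the oxirane C–O bond (Felkin–Anh, the erythro sense usual for α,β-epoxy aldehydes) and by the ligand on chromium, chosen to deliver the dienyl group to the same Si face. The step needs chemoselectivity for the aldehyde beside the oxirane, four silyl ethers and the alkenes, and retention of the (Z)-alkene: the organochromium reagent is non-basic and adds only to aldehydes, the formyl carbon sits on a fully substituted oxirane carbon and so cannot enolise, epimerise or eliminate, and the β,β-disubstituted alkenyl metal does not isomerise. In this one operation all 22 carbons are joined and the last stereocentre is set, so that only desilylation remains.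

Step 19
Reactants: 24 (1S,2Z,4E)-1-[(1S,2S,5R,6S)-4-{[tert-butyl(dimethyl)silyl]oxymethyl}-2,5-bis(triethylsilyloxy)-7-oxabicyclo[4.1.0]hept-3-en-1-yl]-5-[(1S,3R)-2,2-dimethyl-6-methylidene-3-(triethylsilyloxy)cyclohexyl]-3-methylpenta-2,4-dien-1-ol
Product: 25 (1R,2S,5R,6S)-1-{(1S,2Z,4E)-1-hydroxy-5-[(1S,3R)-3-hydroxy-2,2-dimethyl-6-methylidenecyclohexyl]-3-methylpenta-2,4-dien-1-yl}-4-(hydroxymethyl)-7-oxabicyclo[4.1.0]hept-3-ene-2,5-diol
Conditions: HF·pyridine, pyridine, THF, 0 → 25 °C
Reagents that add atoms: none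
Why: Fluoride-mediated cleavage of the three triethylsilyl ethers and the primary tert-butyldimethylsilyl ether under pyridine-buffered conditions, chosen to avoid Payne rearrangement of the epoxy alcohols and ionisation of the dienyl carbinol.

**Compound list**

1 | geranyl acetate, (2E)-3,7-dimethylocta-2,6-dien-1-yl acetate | CC(=O)OC/C=C(\C)CCC=C(C)C | starting material
2 | (2E)-5-[(2R)-3,3-dimethyloxiran-2-yl]-3-methylpent-2-en-1-yl acetate | CC(=O)OC/C=C(\C)CC[C@H]1OC1(C)C | intermediate
3 | [(1S,3R)-3-hydroxy-2,2-dimethyl-6-methylidenecyclohexyl]methyl acetate (hydroxyl and acetoxymethyl cis) | C=C1CC[C@@H](O)C(C)(C)[C@H]1COC(C)=O | intermediate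
4 | (1R,3S)-3-(hydroxymethyl)-2,2-dimethyl-4-methylidenecyclohexan-1-ol | C=C1CC[C@@H](O)C(C)(C)[C@H]1CO | intermediate
5 | (1R,3S)-2,2-dimethyl-4-methylidene-3-{[(1-phenyl-1H-tetrazol-5-yl)sulfanyl]methyl}cyclohexan-1-ol | C=C1CC[C@@H](O)C(C)(C)[C@H]1CSC1=NN=NN1c1ccccc1 | intermediate
6 | (1R,3S)-2,2-dimethyl-4-methylidene-3-{[(1-phenyl-1H-tetrazol-5-yl)sulfonyl]methyl}cyclohexan-1-ol | C=C1CC[C@@H](O)C(C)(C)[C@H]1CS(=O)(=O)C1=NN=NN1c1ccccc1 | intermediate
7 | 5-({[(1S,3R)-2,2-dimethyl-6-methylidene-3-(triethylsilyloxy)cyclohexyl]methyl}sulfonyl)-1-phenyl-1H-tetrazole | C=C1CC[C@@H](O[Si](CC)(CC)CC)C(C)(C)[C@H]1CS(=O)(=O)C1=NN=NN1c1ccccc1 | intermediate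
8 | prop-2-yn-1-ol (propargyl alcohol) | OCC#C | starting material
9 | bromomagnesium (2Z)-3-(bromomagnesio)-2-methylprop-2-en-1-olate (magnesium cis to CH2O) | C/C(CO[Mg]Br)=C/[Mg]Br | intermediate (not isolated)
10 | (2Z)-3-iodo-2-methylprop-2-en-1-ol | C/C(CO)=C/I | intermediate
11 | (2Z)-3-iodo-2-methylprop-2-enal | C/C(C=O)=C/I | intermediate
12 | triethyl{[(1R,3S)-3-[(1E,3Z)-4-iodo-3-methylbuta-1,3-dien-1-yl]-2,2-dimethyl-4-methylidenecyclohexyl]oxy}silane | C=C1CC[C@@H](O[Si](CC)(CC)CC)C(C)(C)[C@H]1/C=C/C(C)=C\I | intermediate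
13 | dimethyl 2,5-dioxocyclohexane-1,4-dicarboxylate (dimethyl succinylsuccinate) | COC(=O)C1CC(=O)C(C(=O)OC)CC1=O | starting material
14 | dimethyl (1S,2S,4S,5S)-2,5-dihydroxycyclohexane-1,4-dicarboxylate (hydroxyls cis to each other) | COC(=O)[C@H]1C[C@H](O)[C@@H](C(=O)OC)C[C@@H]1O | intermediate
15 | dimethyl (1S,2S,4S,5S)-2,5-bis(triethylsilyloxy)cyclohexane-1,4-dicarboxylate | COC(=O)[C@H]1C[C@H](O[Si](CC)(CC)CC)[C@@H](C(=O)OC)C[C@@H]1O[Si](CC)(CC)CC | intermediate
16 | dimethyl (2S,5S)-1,4-bis(phenylselanyl)-2,5-bis(triethylsilyloxy)cyclohexane-1,4-dicarboxylate (mixture at C-1 and C-4) | COC(=O)C1([Se]c2ccccc2)C[C@H](O[Si](CC)(CC)CC)C(C(=O)OC)([Se]c2ccccc2)C[C@@H]1O[Si](CC)(CC)CC | intermediate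
17 | dimethyl (2S,5S)-1,4-bis(phenylseleninyl)-2,5-bis(triethylsilyloxy)cyclohexane-1,4-dicarboxylate | COC(=O)C1([Se](=O)c2ccccc2)C[C@H](O[Si](CC)(CC)CC)C(C(=O)OC)([Se](=O)c2ccccc2)C[C@@H]1O[Si](CC)(CC)CC | intermediate (not isolated)
18 | dimethyl (3S,6S)-3,6-bis(triethylsilyloxy)cyclohexa-1,4-diene-1,4-dicarboxylate (C2-symmetric, silyloxy groups cis) | COC(=O)C1=C[C@H](O[Si](CC)(CC)CC)C(C(=O)OC)=C[C@@H]1O[Si](CC)(CC)CC | intermediate
19 | [(3S,6S)-3,6-bis(triethylsilyloxy)cyclohexa-1,4-diene-1,4-diyl]dimethanol | OCC1=C[C@H](O[Si](CC)(CC)CC)C(CO)=C[C@@H]1O[Si](CC)(CC)CC | intermediate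
20 | [(3S,6S)-4-{[tert-butyl(dimethyl)silyl]oxymethyl}-3,6-bis(triethylsilyloxy)cyclohexa-1,4-dien-1-yl]methanol | OCC1=C[C@H](O[Si](CC)(CC)CC)C(CO[Si](C)(C)C(C)(C)C)=C[C@@H]1O[Si](CC)(CC)CC | intermediate
21 | [(1S,2S,5R,6S)-4-{[tert-butyl(dimethyl)silyl]oxymethyl}-2,5-bis(triethylsilyloxy)-7-oxabicyclo[4.1.0]hept-3-en-1-yl]methanol (oxirane anti to both silyloxy groups) | OC[C@]12O[C@H]1[C@H](O[Si](CC)(CC)CC)C(CO[Si](C)(C)C(C)(C)C)=C[C@@H]2O[Si](CC)(CC)CC | intermediate
22 | (1S,2S,5R,6S)-4-{[tert-butyl(dimethyl)silyl]oxymethyl}-2,5-bis(triethylsilyloxy)-7-oxabicyclo[4.1.0]hept-3-ene-1-carbaldehyde | O=C[C@]12O[C@H]1[C@H](O[Si](CC)(CC)CC)C(CO[Si](C)(C)C(C)(C)C)=C[C@@H]2O[Si](CC)(CC)CC | intermediate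
23 | chloro[(1Z,3E)-dienyl]chromium sulfonamidate (trivalent chromium) carrying the dienyl group of 12 and the deprotonated ligand of step 18 | C=C1CC[C@@H](O[Si](CC)(CC)CC)C(C)(C)[C@H]1/C=C/C(C)=C\[Cr](Cl)N(c1c(C)cccc1C1=N[C@@H](C(C)C)CO1)S(C)(=O)=O | intermediate (not isolated)
24 | (1S,2Z,4E)-1-[(1S,2S,5R,6S)-4-{[tert-butyl(dimethyl)silyl]oxymethyl}-2,5-bis(triethylsilyloxy)-7-oxabicyclo[4.1.0]hept-3-en-1-yl]-5-[(1S,3R)-2,2-dimethyl-6-methylidene-3-(triethylsilyloxy)cyclohexyl]-3-methylpenta-2,4-dien-1-ol | C=C1CC[C@@H](O[Si](CC)(CC)CC)C(C)(C)[C@H]1/C=C/C(C)=C\[C@H](O)[C@]12O[C@H]1[C@H](O[Si](CC)(CC)CC)C(CO[Si](C)(C)C(C)(C)C)=C[C@@H]2O[Si](CC)(CC)CC | intermediate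
25 | (1R,2S,5R,6S)-1-{(1S,2Z,4E)-1-hydroxy-5-[(1S,3R)-3-hydroxy-2,2-dimethyl-6-methylidenecyclohexyl]-3-methylpenta-2,4-dien-1-yl}-4-(hydroxymethyl)-7-oxabicyclo[4.1.0]hept-3-ene-2,5-diol | C=C1CC[C@@H](O)C(C)(C)[C@H]1/C=C/C(C)=C\[C@H](O)[C@]12O[C@H]1[C@H](O)C(CO)=C[C@@H]2O | target

**Step count and risks**

Total step count: 19. Longest linear sequence: 10 steps (13 → 14 → 15 → 16 → 18 → 19 → 20 → 21 → 22 → 24 → 25).

The three steps most likely to fail:

First, step 18. The dienylchromium species may add to the wrong face of the hindered formyl group, with the substrate bias overriding the ligand, or the neopentyl-type aldehyde may react so slowly that the organochromium species is lost to protonation. The fallback sets out from 12 and 22 and returns at 24. The two are coupled without the chiral ligand (CrCl2, NiCl2 cat., DMSO), which should give the carbinol as an epimer mixture containing the (1R)-epimer of 24 F1. The mixture is oxidised with Dess–Martin periodinane to the (2Z,4E)-dienone F2, which is reduced at once (NaBH4, CeCl3·7H2O, MeOH, −78 °C) before oxa-electrocyclisation of the (Z)-dienone can compete. The stereocentre is then set by hydride addition to a ketone and not by carbon addition to an aldehyde, so the same Felkin–Anh bias that misdirected the carbon nucleophile should now lead to 24.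

Second, step 10. The strongly enolised bis(β-keto ester) may be hydrogenated slowly, or with incomplete control at one of the two carbonyls. The fallback sets out from 13 and returns at 16. NaBH4 in MeOH should give dimethyl 2,5-dihydroxycyclohexane-1,4-dicarboxylate as a stereoisomer mixture F3. Burkholderia cepacia lipase with vinyl acetate should acylate only R-configured carbinols, converting the unwanted isomers into the (2R,5R)-diacetate F4 and the monoacetate of the (2R,5S)-diols F5, which are separated by chromatography. The untouched (2S,5S)-diol F6 (a mixture at the two ester carbons) is silylated (Et3SiCl, imidazole) to the bis(triethylsilyl) ether F7, and selenenylation as in step 12 erases the ester centres and gives 16. Here the absolute configuration comes from a resolution, not from the hydrogenation catalyst.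

Third, step 12. The ester enolates may eliminate triethylsilanolate (β-elimination), or the second selenenylation may stay incomplete. The fallback sets out from 14 and returns at 18. The unprotected diol 14 is converted with LiN(iPr)2 (4.6 equiv, THF, −78 °C) into its bis(alkoxide) bis(enolate), which carries no leaving group, and trapped with PhSeBr to give the bis-selenide diol F8. Oxidation (30% H2O2, pyridine, CH2Cl2, 0 °C) should give, through the bis-selenoxide F9, the diene diol diester F10, which is silylated at once (Et3SiCl, imidazole, DMF) to 18.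

Further compounds
F1 | step 18 | (1R,2Z,4E)-1-[(1S,2S,5R,6S)-4-{[tert-butyl(dimethyl)silyl]oxymethyl}-2,5-bis(triethylsilyloxy)-7-oxabicyclo[4.1.0]hept-3-en-1-yl]-5-[(1S,3R)-2,2-dimethyl-6-methylidene-3-(triethylsilyloxy)cyclohexyl]-3-methylpenta-2,4-dien-1-ol (carbinol epimer of 24) | C=C1CC[C@@H](O[Si](CC)(CC)CC)C(C)(C)[C@H]1/C=C/C(C)=C\[C@@H](O)[C@]12O[C@H]1[C@H](O[Si](CC)(CC)CC)C(CO[Si](C)(C)C(C)(C)C)=C[C@@H]2O[Si](CC)(CC)CC
F2 | step 18 | (2Z,4E)-1-[(1S,2S,5R,6S)-4-{[tert-butyl(dimethyl)silyl]oxymethyl}-2,5-bis(triethylsilyloxy)-7-oxabicyclo[4.1.0]hept-3-en-1-yl]-5-[(1S,3R)-2,2-dimethyl-6-methylidene-3-(triethylsilyloxy)cyclohexyl]-3-methylpenta-2,4-dien-1-one | C=C1CC[C@@H](O[Si](CC)(CC)CC)C(C)(C)[C@H]1/C=C/C(C)=C\C(=O)[C@]12O[C@H]1[C@H](O[Si](CC)(CC)CC)C(CO[Si](C)(C)C(C)(C)C)=C[C@@H]2O[Si](CC)(CC)CC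
F3 | step 10 | dimethyl 2,5-dihydroxycyclohexane-1,4-dicarboxylate (stereoisomer mixture) | COC(=O)C1CC(O)C(C(=O)OC)CC1O
F4 | step 10 | dimethyl (2R,5R)-2,5-diacetoxycyclohexane-1,4-dicarboxylate (ester carbons unassigned) | COC(=O)C1C[C@@H](OC(C)=O)C(C(=O)OC)C[C@H]1OC(C)=O
F5 | step 10 | dimethyl (2R,5S)-2-acetoxy-5-hydroxycyclohexane-1,4-dicarboxylate (ester carbons unassigned) | COC(=O)C1C[C@@H](OC(C)=O)C(C(=O)OC)C[C@@H]1O
F6 | step 10 | dimethyl (2S,5S)-2,5-dihydroxycyclohexane-1,4-dicarboxylate (mixture at the ester carbons) | COC(=O)C1C[C@H](O)C(C(=O)OC)C[C@@H]1O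
F7 | step 10 | dimethyl (2S,5S)-2,5-bis(triethylsilyloxy)cyclohexane-1,4-dicarboxylate (mixture at the ester carbons) | COC(=O)C1C[C@H](O[Si](CC)(CC)CC)C(C(=O)OC)C[C@@H]1O[Si](CC)(CC)CC
F8 | step 12 | dimethyl (2S,5S)-2,5-dihydroxy-1,4-bis(phenylselanyl)cyclohexane-1,4-dicarboxylate (mixture at C-1 and C-4) | COC(=O)C1([Se]c2ccccc2)C[C@H](O)C(C(=O)OC)([Se]c2ccccc2)C[C@@H]1O
F9 | step 12 | dimethyl (2S,5S)-2,5-dihydroxy-1,4-bis(phenylseleninyl)cyclohexane-1,4-dicarboxylate | COC(=O)C1([Se](=O)c2ccccc2)C[C@H](O)C(C(=O)OC)([Se](=O)c2ccccc2)C[C@@H]1O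
F10 | step 12 | dimethyl (3S,6S)-3,6-dihydroxycyclohexa-1,4-diene-1,4-dicarboxylate | COC(=O)C1=C[C@H](O)C(C(=O)OC)=C[C@@H]1O
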